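**Retrosynthetic overview**

1. The side chain is numbered from the ether oxygen: C1 is OCH2, C2=C3 is the E-trisubstituted alkene, C6 is the carbinol and C7=C8 is the isopropenyl group. The strategy rests on the array C2=C3–C4–C5–C6(OH): once C6 is the ketone this is a γ,δ-unsaturated ketone, which a Claisen rearrangement forming C4–C5 delivers.
2. Backwards: the cinnamyl alcohol comes from a methyl cinnamate by hydride reduction; the (R)-C6 carbinol from the isopropenyl ketone by oxazaborolidine-catalysed reduction; C4–C5 from an olefinic ketal Claisen rearrangement of ArOCH2–CH(OH)–C(CH3)=CH2 with 3,3-dimethoxy-2-methylbut-1-ene.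
3. The Claisen substrate comes from an aryloxyacetaldehyde and an isopropenylchromium reagent; the aldehyde from methyl sinapate and bromoacetaldehyde diethyl acetal; methyl sinapate from syringaldehyde by Wittig olefination; the ketal from 3-methylbutan-2-one.
4. No ring is formed at any stage. The benzene ring is bought with syringaldehyde, and the chain is grown on its phenol oxygen in the order cinnamate arm, C1–C2 tether, C3/C4 methallyl unit, C5–C8 unit.

Key step: step 8

Remark: the SMILES is read as the (R)-carbinol at C6 (CIP order OH > isopropenyl > CH2 > H) with both alkenes E; intermediates whose centres are not specified are racemic or diastereomer mixtures.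

**Route**

Step 1
Reactants: 1 syringaldehyde; 2 methyl (triphenylphosphoranylidene)acetate
Product: 3 methyl (E)-sinapate
Conditions: toluene, 100 °C
Reagents that add atoms: none
Why: Wittig olefination with a stabilised ylide tolerates the free phenol and should give the E-cinnamate, because reversible oxaphosphetane formation favours the trans product.

Step 2
Reactants: 3 methyl (E)-sinapate; 4 bromoacetaldehyde diethyl acetal
Product: 5 methyl (E)-3-[4-(2,2-diethoxyethoxy)-3,5-dimethoxyphenyl]prop-2-enoate
Conditions: K2CO3, KI (cat.), DMF, 110 °C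
Reagents that add atoms: none
Why: Williamson ether synthesis, in which the phenoxide displaces the primary bromide (iodide catalysis helps the sluggish β,β-dialkoxy halide) while the ester is inert to anhydrous carbonate.

Step 3
Reactants: 5 methyl (E)-3-[4-(2,2-diethoxyethoxy)-3,5-dimethoxyphenyl]prop-2-enoate
Product: 6 methyl (E)-3-[3,5-dimethoxy-4-(2-oxoethoxy)phenyl]prop-2-enoate
Conditions: 2 M aq. HCl, THF, 50 °C; crude aldehyde used at once
Reagents that add atoms: water, O
Why: Acid-catalysed acetal hydrolysis under dilute acid should leave the methyl ester and aryl ether intact, and both ortho positions are blocked so no benzofuran closure can follow.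

Step 4
Reactants: 6 methyl (E)-3-[3,5-dimethoxy-4-(2-oxoethoxy)phenyl]prop-2-enoate; 7 2-bromopropene
Product: 9 racemic methyl (E)-3-[4-(2-hydroxy-3-methylbut-3-enyloxy)-3,5-dimethoxyphenyl]prop-2-enoate, via isopropenylchromium dichloride 8 (not isolated)
Conditions: CrCl2 (4 equiv), NiCl2 (2 mol %), DMF, 25 °C; then H2O
Reagents that add atoms: none
Why: Nozaki–Hiyama–Kishi reaction, in which 7 adds oxidatively to zerovalent nickel (formed from NiCl2 by CrCl2) and transmetalates to trivalent chromium to give 8, which adds to the aldehyde only and leaves the cinnamate untouched; the new carbinol centre is racemic, which is acceptable because step 8 destroys it.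

Step 5
Reactants: 10 3-methylbutan-2-one
Product: 11 3-bromo-3-methylbutan-2-one
Conditions: Br2, HBr (cat.), CH2Cl2 (no alcohol cosolvent), 0 °C to rt; distil
Reagents that add atoms: bromine, BrBr
Why: Acid-catalysed α-bromination of a ketone in a non-hydroxylic solvent proceeds through the more substituted enol and should give the tertiary bromide.

Step 6
Reactants: 11 3-bromo-3-methylbutan-2-one
Product: 12 2-bromo-3,3-dimethoxy-2-methylbutane
Conditions: HC(OMe)3, MeOH, TsOH (cat.), rt to 40 °C; NaOMe quench
Reagents that add atoms: trimethyl orthoformate, COC(OC)OC; methanol, CO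
Why: Acid-catalysed dimethyl ketal formation is driven to completion by the orthoformate, which consumes the water formed.

Step 7
Reactants: 12 2-bromo-3,3-dimethoxy-2-methylbutane
Product: 13 3,3-dimethoxy-2-methylbut-1-ene
Conditions: KOt-Bu, DMSO, rt to 50 °C; distil
Reagents that add atoms: none
Why: E2 dehydrobromination can give only one alkene, since the sole β-hydrogens are on the geminal methyl groups, and the ketal is stable to base.

Step 8
Reactants: 9 racemic methyl (E)-3-[4-(2-hydroxy-3-methylbut-3-enyloxy)-3,5-dimethoxyphenyl]prop-2-enoate; 13 3,3-dimethoxy-2-methylbut-1-ene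
Product: 16 methyl (E)-3-[4-[(2E)-3,7-dimethyl-6-oxoocta-2,7-dienyloxy]-3,5-dimethoxyphenyl]prop-2-enoate, via mixed ketal 14 (not isolated), via allyl dienyl ether 15 (not isolated)
Conditions: 13 (5 equiv), 2,4-dinitrophenol (10 mol %), toluene, 110 °C, MeOH distilled off
Reagents that add atoms: none
Why: Acid-catalysed exchange of the secondary hydroxyl of 9 into ketal 13 gives mixed ketal 14, which loses methanol (only the ketal methyl carries a β-hydrogen) to the 2-allyloxy-3-methylbuta-1,3-diene 15; this allyl vinyl ether undergoes a concerted suprafacial [3,3]-sigmatropic shift that joins the enol-ether CH2 to the terminal CH2 of the methallyl unit (the C4–C5 bond), moves the double bond to C2=C3 and unveils the C6 carbonyl carrying the isopropenyl group. The closest known reaction type is the Johnson-type olefinic ketal Claisen rearrangement of secondary 2-methylallylic alcohols, used to build E-trisubstituted alkenes in polyprenoid chains. No ring is closed and no stereocentre is created; the racemic carbinol carbon of 9 becomes the trigonal carbon C2, so its configuration does not matter. The selectivity needed is E geometry at C2=C3, which the chair transition state secures because the CH2OAr group on the carbinol carbon sits equatorial to avoid a 1,3-diaxial contact with the isopropenyl group on the enol-ether carbon. Chemoselectivity comes from the substrate: the tether in 9 is a homoallyl aryl ether that cannot undergo an aromatic Claisen shift, the allyl aryl ether in 16 has both ortho positions occupied by methoxy groups and the para position by the cinnamate, and the ester is indifferent to a weak phenolic acid at 110 °C.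

Step 9
Reactants: 16 methyl (E)-3-[4-[(2E)-3,7-dimethyl-6-oxoocta-2,7-dienyloxy]-3,5-dimethoxyphenyl]prop-2-enoate
Product: 17 methyl (E)-3-[4-[(2E,6R)-6-hydroxy-3,7-dimethylocta-2,7-dienyloxy]-3,5-dimethoxyphenyl]prop-2-enoate
Conditions: (S)-2-methyl-CBS-oxazaborolidine (0.2 equiv), catecholborane (1.8 equiv), toluene, −78 °C; aq. NaHCO3 work-up
Reagents that add atoms: none
Why: Corey–Bakshi–Shibata reduction, in which the ketone binds the ring boron anti to its larger substituent (the α-branched isopropenyl group) and hydride is delivered from the nitrogen-bound catecholborane to one face; with the (S)-catalyst this is predicted to set the (R)-carbinol (same sense as acetophenone to (R)-1-phenylethanol), the ester and alkenes are not reduced at −78 °C, and the assignment should be confirmed by Mosher ester analysis on the first batch.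

Step 10
Reactants: 17 methyl (E)-3-[4-[(2E,6R)-6-hydroxy-3,7-dimethylocta-2,7-dienyloxy]-3,5-dimethoxyphenyl]prop-2-enoate
Product: 18 (3R,6E)-8-[4-[(E)-3-hydroxyprop-1-enyl]-2,6-dimethoxyphenoxy]-2,6-dimethylocta-1,6-dien-3-ol (target CNP0161487.1)
Conditions: i-Bu2AlH (4 equiv), CH2Cl2, −78 to −20 °C; aq. KNaC4H4O6
Reagents that add atoms: none
Why: 1,2-Reduction of an α,β-unsaturated ester by i-Bu2AlH should give the cinnamyl alcohol without touching alkenes or aryl ethers; one equivalent is consumed by the free hydroxyl and the carbinol stereocentre is not affected.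

**Compound list**

1 | syringaldehyde (4-hydroxy-3,5-dimethoxybenzaldehyde) | COc1cc(C=O)cc(OC)c1O | starting material
2 | methyl (triphenylphosphoranylidene)acetate | COC(=O)C=P(c1ccccc1)(c1ccccc1)c1ccccc1 | starting material
3 | methyl (E)-sinapate | COC(=O)/C=C/c1cc(OC)c(O)c(OC)c1 | intermediate
4 | bromoacetaldehyde diethyl acetal | CCOC(CBr)OCC | starting material
5 | methyl (E)-3-[4-(2,2-diethoxyethoxy)-3,5-dimethoxyphenyl]prop-2-enoate | CCOC(COc1c(OC)cc(/C=C/C(=O)OC)cc1OC)OCC | intermediate
6 | methyl (E)-3-[3,5-dimethoxy-4-(2-oxoethoxy)phenyl]prop-2-enoate | COC(=O)/C=C/c1cc(OC)c(OCC=O)c(OC)c1 | intermediate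
7 | 2-bromopropene | C=C(C)Br | starting material
8 | isopropenylchromium dichloride (trivalent chromium) | C=C(C)[Cr](Cl)Cl | intermediate
9 | racemic methyl (E)-3-[4-(2-hydroxy-3-methylbut-3-enyloxy)-3,5-dimethoxyphenyl]prop-2-enoate | C=C(C)C(O)COc1c(OC)cc(/C=C/C(=O)OC)cc1OC | intermediate
10 | 3-methylbutan-2-one | CC(=O)C(C)C | starting material
11 | 3-bromo-3-methylbutan-2-one | CC(=O)C(C)(C)Br | intermediate
12 | 2-bromo-3,3-dimethoxy-2-methylbutane | COC(C)(OC)C(C)(C)Br | intermediate
13 | 3,3-dimethoxy-2-methylbut-1-ene | C=C(C)C(C)(OC)OC | intermediate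
14 | mixed ketal, methyl (E)-3-[4-[2-(2-methoxy-3-methylbut-3-en-2-yloxy)-3-methylbut-3-enyloxy]-3,5-dimethoxyphenyl]prop-2-enoate (diastereomer mixture) | C=C(C)C(C)(OC)OC(COc1c(OC)cc(/C=C/C(=O)OC)cc1OC)C(C)=C | intermediate
15 | allyl dienyl ether, methyl (E)-3-[3,5-dimethoxy-4-[3-methyl-2-(3-methylbuta-1,3-dien-2-yloxy)but-3-enyloxy]phenyl]prop-2-enoate (racemic) | C=C(C)C(=C)OC(COc1c(OC)cc(/C=C/C(=O)OC)cc1OC)C(C)=C | intermediate
16 | methyl (E)-3-[4-[(2E)-3,7-dimethyl-6-oxoocta-2,7-dienyloxy]-3,5-dimethoxyphenyl]prop-2-enoate | C=C(C)C(=O)CC/C(C)=C/COc1c(OC)cc(/C=C/C(=O)OC)cc1OC | intermediate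
17 | methyl (E)-3-[4-[(2E,6R)-6-hydroxy-3,7-dimethylocta-2,7-dienyloxy]-3,5-dimethoxyphenyl]prop-2-enoate | C=C(C)[C@H](O)CC/C(C)=C/COc1c(OC)cc(/C=C/C(=O)OC)cc1OC | intermediate
18 | (3R,6E)-8-[4-[(E)-3-hydroxyprop-1-enyl]-2,6-dimethoxyphenoxy]-2,6-dimethylocta-1,6-dien-3-ol | C=C(C)[C@H](O)CC/C(C)=C/COc1c(OC)cc(/C=C/CO)cc1OC | target

**Totals**

Total step count: 10.
Longest linear sequence: 7 steps (steps 1, 2, 3, 4, 8, 9, 10 from syringaldehyde); the three-step ketal branch (steps 5 to 7) joins at step 8.

**Steps most likely to fail**

Step 8. The 2-alkoxydiene formed in the flask may polymerise or undergo Diels–Alder dimerisation before it rearranges, exchange into the hindered secondary alcohol may stall, and the isopropenyl ketone product may degrade on prolonged heating. The fallback sets out from 9 and 10 and returns at 16, and keeps the same C4–C5 bond formation but never generates a diene. Ketone 10 would be chlorinated at the tertiary carbon with SO2Cl2 to 3-chloro-3-methylbutan-2-one F1 and ketalised (HC(OMe)3, MeOH, TsOH) to 3-chloro-2,2-dimethoxy-3-methylbutane F2. Heating 9 with F2 and catalytic 2,4-dinitrophenol in toluene should pass through the mixed chloro ketal F3 and the simple 2-alkoxyalkene (chloro enol ether) F4, whose Claisen rearrangement gives the tertiary α-chloro ketone F5. Dehydrochlorination of F5 with LiBr and Li2CO3 in DMF at 100 °C would then introduce the isopropenyl double bond and give 16.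

Step 9. Facial discrimination between the isopropenyl group and the primary alkyl chain may be poor, and conjugate hydride delivery to the enone may compete. The fallback sets out from 16 and returns at 17, replacing asymmetric induction by resolution. Luche reduction (NaBH4, CeCl3·7H2O, MeOH, −20 °C) should give the racemic allylic alcohol F6 by clean 1,2-reduction. Sharpless kinetic resolution of F6 (Ti(Oi-Pr)4, L-(+)-diisopropyl tartrate, t-BuOOH about 0.6 equiv, 4 Å sieves, CH2Cl2, −20 °C), run somewhat past half conversion, is expected to epoxidise the (S)-enantiomer to the erythro epoxy alcohol F7 and leave the (R)-alcohol 17, separable by chromatography. The remote trisubstituted alkene and the cinnamate are not allylic alcohols and should not react.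

Step 2. Displacement on the β,β-dialkoxy bromide by the hindered 2,6-dimethoxyphenoxide may be slow enough that ester cleavage or decomposition at high temperature takes over, and the aldehyde made from its product is prone to hydration and oligomerisation. The fallback sets out from 3 and returns at 9, bypassing the aldehyde and the chromium addition altogether. Heating 3 with K2CO3 in DMF at 80 °C and racemic 2-(prop-1-en-2-yl)oxirane F8 (prepared from methacrolein with trimethylsulfonium iodide and NaH in DMSO, Corey–Chaykovsky epoxidation) should open the epoxide at its unsubstituted carbon and give 9 directly.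

**Further compounds**

F1 | step 8 | 3-chloro-3-methylbutan-2-one | CC(=O)C(C)(C)Cl
F2 | step 8 | 3-chloro-2,2-dimethoxy-3-methylbutane | COC(C)(OC)C(C)(C)Cl
F3 | step 8 | mixed chloro ketal, methyl (E)-3-[4-[2-(3-chloro-2-methoxy-3-methylbutan-2-yloxy)-3-methylbut-3-enyloxy]-3,5-dimethoxyphenyl]prop-2-enoate | COC(C)(OC(COc1c(OC)cc(/C=C/C(=O)OC)cc1OC)C(C)=C)C(C)(C)Cl
F4 | step 8 | chloro enol ether, methyl (E)-3-[4-[2-(3-chloro-3-methylbut-1-en-2-yloxy)-3-methylbut-3-enyloxy]-3,5-dimethoxyphenyl]prop-2-enoate | C=C(OC(COc1c(OC)cc(/C=C/C(=O)OC)cc1OC)C(C)=C)C(C)(C)Cl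
F5 | step 8 | methyl (E)-3-[4-[(2E)-7-chloro-3,7-dimethyl-6-oxooct-2-enyloxy]-3,5-dimethoxyphenyl]prop-2-enoate | CC(C)(Cl)C(=O)CC/C(C)=C/COc1c(OC)cc(/C=C/C(=O)OC)cc1OC
F6 | step 9 | racemic methyl (E)-3-[4-[(2E)-6-hydroxy-3,7-dimethylocta-2,7-dienyloxy]-3,5-dimethoxyphenyl]prop-2-enoate | C=C(C)C(O)CC/C(C)=C/COc1c(OC)cc(/C=C/C(=O)OC)cc1OC
F7 | step 9 | methyl (E)-3-[4-[(2E,6S)-6-hydroxy-3-methyl-6-[(2R)-2-methyloxiran-2-yl]hex-2-enyloxy]-3,5-dimethoxyphenyl]prop-2-enoate | C[C@@]1(CO1)[C@@H](O)CC/C(C)=C/COc1c(OC)cc(/C=C/C(=O)OC)cc1OC
F8 | step 2 | racemic 2-(prop-1-en-2-yl)oxirane | C=C(C)C1CO1
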